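**Plan**

Drimane numbering is used: ring A = C1–C5 and C10, ring B = C5–C10, C11 = formyl carbon on C9, C12 = methyl on C8.

- Retrosynthesis cuts, in order: the C6–O acyl bond; the C5–H/C6–O pair (syn hydroboration of a 5,7-diene); C9–OH (oxygen transfer to an extended ester enolate); C9–C11 (carbonylation of a C9 enol triflate); and finally C8, taken out of ring B to leave a cyclopentanone.
- Forward: ring A is completed on a commercial enantiopure bicyclic enedione (gem-dimethylation at C4 with the alkene driven to C5=C6, then deoxygenation at C3). Ring B starts five-membered (C5, C6, C7, C9, C10) and becomes six-membered when C8, carrying C12, is inserted into the C9–C7 bond.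
- What makes the event possible: the C9 carbonyl sits between quaternary C10 and the allylic methylene C7, so only C7 should migrate. The new ketone can then enolize only toward C8, which gives one enol triflate and one site for C11.
- Stereochemistry: C10 comes from the starting enedione. C9 (α-OH), C5 (α-H) and C6 (α-O) are all set by reagent attack anti to the axial C10 methyl. The all-E triene comes from the acid.

Key step: step 5

Remark: (2E,4E,6E)-octa-2,4,6-trienoic acid is taken as a purchased reagent.

**Route**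

Step 1
Reactants: 1 (7aS)-7a-methyl-2,3,7,7a-tetrahydro-1H-indene-1,5(6H)-dione
Product: 2 (7a'S)-7a'-methyl-2',3',7',7a'-tetrahydrospiro[1,3-dioxolane-2,1'-inden]-5'(6'H)-one
Conditions: HOCH2CH2OH, p-TsOH·H2O (cat.), 4 Å MS, rt
Reagents that add atoms: ethylene glycol, OCCO
Why: Acetalization; the saturated cyclopentanone carbonyl (future C9) is more electrophilic than the conjugated enone carbonyl, so mild acid with a drying agent should mask it alone without moving the double bond.

Step 2
Reactants: 2 (7a'S)-7a'-methyl-2',3',7',7a'-tetrahydrospiro[1,3-dioxolane-2,1'-inden]-5'(6'H)-one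
Product: 3 (7a'S)-4',4',7a'-trimethyl-2',4',7',7a'-tetrahydrospiro[1,3-dioxolane-2,1'-inden]-5'(6'H)-one
Conditions: KOt-Bu (excess), MeI, t-BuOH, rt
Reagents that add atoms: iodomethane, CI
Why: Deconjugative α,α-dimethylation of an enone through its extended dienolate; both methyl groups enter at C4 and the alkene is driven into the C5=C6 position, with no new stereocenter and C10 untouched.

Step 3
Reactants: 3 (7a'S)-4',4',7a'-trimethyl-2',4',7',7a'-tetrahydrospiro[1,3-dioxolane-2,1'-inden]-5'(6'H)-one
Product: 5 (7a'S)-4',4',7a'-trimethyl-2',4',5',6',7',7a'-hexahydrospiro[1,3-dioxolane-2,1'-indene], via hydrazone 4 (not isolated)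
Conditions: N2H4·H2O, KOH, diethylene glycol, 130 then 200 °C
Reagents that add atoms: none
Why: Wolff–Kishner reduction removes the C3 carbonyl under base, which the ketal tolerates; C4 is quaternary, so the hydrazone anion cannot pull the C5=C6 alkene into conjugation.

Step 4
Reactants: 5 (7a'S)-4',4',7a'-trimethyl-2',4',5',6',7',7a'-hexahydrospiro[1,3-dioxolane-2,1'-indene]
Product: 6 (7aS)-4,4,7a-trimethyl-2,4,5,6,7,7a-hexahydro-1H-inden-1-one
Conditions: 1 M HCl, THF, rt
Reagents that add atoms: water, O
Why: Acid-catalysed acetal hydrolysis; the trisubstituted ring-fusion alkene is the stable position in this hydrindenone, so mild acid should not conjugate it.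

Step 5
Reactants: 6 (7aS)-4,4,7a-trimethyl-2,4,5,6,7,7a-hexahydro-1H-inden-1-one
Product: 7 (10S)-11-nordrim-5-en-9-one (both C8 epimers)
Conditions: CH3CHN2 (ethereal, freshly prepared), BF3·OEt2, Et2O, −78 to −20 °C
Reagents that add atoms: diazoethane, CC=[N+]=[N-]
Why: BF3 activates the C9 carbonyl, diazoethane adds through carbon to give a β-oxido diazonium betaine, and loss of N2 is coupled to a 1,2-shift of the allylic methylene C7 from C9 to the new carbon, which becomes C8 and brings C12 with it (Lewis acid-promoted diazoalkane homologation of a cycloalkanone, Tiffeneau–Demjanov family). No ring is closed by cyclization: the five-membered ring (C5, C6, C7, C9, C10) grows to six-membered ring B by insertion of C8 into the C9–C7 bond. The only new stereocenter, C8, is not controlled and need not be, because it becomes trigonal in step 6. The step needs regioselectivity (C7, not quaternary C10, must migrate) and a single insertion: the betaine should place its diazonium group anti to the less hindered allylic C7, and the product ketone, flanked by quaternary C10 and tertiary C8, is far less reactive than 6. Low temperature keeps the non-conjugated C5=C6 bond in place.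

Step 6
Reactants: 7 (10S)-11-nordrim-5-en-9-one (both C8 epimers)
Product: 9 (10S)-11-nordrima-5,8-dien-9-yl trifluoromethanesulfonate, via potassium enolate 8 (not isolated)
Conditions: KN(SiMe3)2, THF, −78 to 0 °C; then PhNTf2
Reagents that add atoms: N-phenylbis(trifluoromethanesulfonimide), O=S(=O)(N(c1ccccc1)S(=O)(=O)C(F)(F)F)C(F)(F)F
Why: Enol triflate formation; the ketone can enolize only toward C8 because C10 is quaternary, so one tetrasubstituted enolate forms and is O-sulfonylated, which erases the uncontrolled C8 center.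

Step 7
Reactants: 9 (10S)-11-nordrima-5,8-dien-9-yl trifluoromethanesulfonate
Product: 10 methyl (10S)-drima-5,8-dien-11-oate
Conditions: Pd(OAc)2 (cat.), dppp, CO (1 atm), MeOH, Et3N, DMF, 70 °C
Reagents that add atoms: carbon monoxide, [C-]#[O+]; methanol, CO
Why: Palladium-catalysed alkoxycarbonylation of an enol triflate (oxidative addition to zerovalent palladium, CO insertion, methanolysis) installs C11 on C9; the skipped C5=C6 alkene is inert.

Step 8
Reactants: 10 methyl (10S)-drima-5,8-dien-11-oate
Product: 12 methyl (9R,10S)-9-hydroxydrima-5,7-dien-11-oate, via lithium trienolate 11 (not isolated)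
Conditions: LiN(i-Pr)2, THF/HMPA, −78 °C; then 2-(phenylsulfonyl)-3-phenyloxaziridine
Reagents that add atoms: 2-(phenylsulfonyl)-3-phenyloxaziridine, O=S(=O)(c1ccccc1)N1OC1c1ccccc1
Why: Deconjugative α-hydroxylation of an extended ester enolate; the base removes the doubly allylic C7–H (more acidic than the C12 methyl hydrogens), and the bulky oxaziridine transfers oxygen to C9 of the planar trienolate from the face anti to the axial C10 methyl, which should give the 9α-alcohol and the 5,7-diene.

Step 9
Reactants: 12 methyl (9R,10S)-9-hydroxydrima-5,7-dien-11-oate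
Product: 13 (9R,10S)-drima-5,7-diene-9,11-diol
Conditions: LiAlH4, THF, 0 °C
Reagents that add atoms: none
Why: Hydride reduction of the ester to the primary alcohol; the diene and the tertiary alkoxide are inert to LiAlH4.

Step 10
Reactants: 13 (9R,10S)-drima-5,7-diene-9,11-diol
Product: 14 (9R,10S)-9,11-O-isopropylidenedrima-5,7-diene-9,11-diol
Conditions: 2-methoxypropene, PPTS (cat.), CH2Cl2, 0 °C
Reagents that add atoms: 2-methoxypropene, COC(C)=C
Why: Acetonide formation by mild acid-catalysed ketal exchange; it removes the free hydroxyls that could direct borane in step 11 and holds C11 at the alcohol level through the acylation.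

Step 11
Reactants: 14 (9R,10S)-9,11-O-isopropylidenedrima-5,7-diene-9,11-diol
Product: 16 (5S,6S,9R,10S)-9,11-O-isopropylidenedrim-7-ene-6,9,11-triol, via allylic borane 15 (not isolated)
Conditions: BH3·THF, THF, 0 °C to rt; then NaOH, H2O2
Reagents that add atoms: hydrogen peroxide, OO
Why: Hydroboration–oxidation of a conjugated 5,7-diene, as known for steroidal 5,7-dienes; B–H adds syn across C5=C6 from the α-face (anti to the C10 methyl and the axial C4 methyl) with boron at C6, which should give the trans ring fusion and, after oxidation with retention, the 6α-alcohol, while the more hindered C7=C8 bond stays.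

Step 12
Reactants: 16 (5S,6S,9R,10S)-9,11-O-isopropylidenedrim-7-ene-6,9,11-triol; 17 (2E,4E,6E)-octa-2,4,6-trienoic acid
Product: 19 (5S,6S,9R,10S)-9,11-O-isopropylidene-9,11-dihydroxydrim-7-en-6-yl (2E,4E,6E)-octa-2,4,6-trienoate, via mixed anhydride 18 (not isolated)
Conditions: 17, 2,4,6-Cl3C6H2COCl, Et3N, THF, rt; then 16, DMAP, toluene, 60 °C
Reagents that add atoms: none
Why: Yamaguchi esterification; the mixed anhydride with DMAP acylates the hindered secondary allylic 6α-hydroxyl with retention at C6, and the triene geometry is that of the acid.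

Step 13
Reactants: 19 (5S,6S,9R,10S)-9,11-O-isopropylidene-9,11-dihydroxydrim-7-en-6-yl (2E,4E,6E)-octa-2,4,6-trienoate
Product: 20 (5S,6S,9R,10S)-9,11-dihydroxydrim-7-en-6-yl (2E,4E,6E)-octa-2,4,6-trienoate
Conditions: 80% aq. AcOH, rt
Reagents that add atoms: none
Why: Mild acid hydrolysis of the dioxolane; the allylic ester and the tertiary allylic alcohol (next to the electron-poor CH2O carbon) should survive.

Step 14
Reactants: 20 (5S,6S,9R,10S)-9,11-dihydroxydrim-7-en-6-yl (2E,4E,6E)-octa-2,4,6-trienoate
Product: 21 (5S,6S,9R,10S)-9-hydroxy-11-oxodrim-7-en-6-yl (2E,4E,6E)-octa-2,4,6-trienoate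
Conditions: TEMPO (cat.), PhI(OAc)2, CH2Cl2, rt
Reagents that add atoms: none
Why: Oxoammonium (TEMPO) oxidation with a hypervalent iodine co-oxidant is selective for the primary alcohol; the tertiary 9-hydroxyl cannot be oxidized and C9 has no hydrogen, so the α-hydroxy aldehyde cannot epimerize.

**Compound list**

1 | (7aS)-7a-methyl-2,3,7,7a-tetrahydro-1H-indene-1,5(6H)-dione | C[C@]12CCC(=O)C=C1CCC2=O | starting material
2 | (7a'S)-7a'-methyl-2',3',7',7a'-tetrahydrospiro[1,3-dioxolane-2,1'-inden]-5'(6'H)-one | C[C@]12CCC(=O)C=C1CCC23OCCO3 | intermediate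
3 | (7a'S)-4',4',7a'-trimethyl-2',4',7',7a'-tetrahydrospiro[1,3-dioxolane-2,1'-inden]-5'(6'H)-one | C[C@]12CCC(=O)C(C)(C)C1=CCC23OCCO3 | intermediate
4 | hydrazone of 3 (not isolated) | C[C@]12CCC(=NN)C(C)(C)C1=CCC23OCCO3 | intermediate
5 | (7a'S)-4',4',7a'-trimethyl-2',4',5',6',7',7a'-hexahydrospiro[1,3-dioxolane-2,1'-indene] | C[C@]12CCCC(C)(C)C1=CCC23OCCO3 | intermediate
6 | (7aS)-4,4,7a-trimethyl-2,4,5,6,7,7a-hexahydro-1H-inden-1-one | C[C@]12CCCC(C)(C)C1=CCC2=O | intermediate
7 | (10S)-11-nordrim-5-en-9-one, i.e. (8aS)-2,5,5,8a-tetramethyl-3,5,6,7,8,8a-hexahydronaphthalen-1(2H)-one, both C8 epimers | C[C@]12CCCC(C)(C)C1=CCC(C)C2=O | intermediate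
8 | potassium enolate of 7 (not isolated) | C[C@]12CCCC(C)(C)C1=CCC(C)=C2[O-].[K+] | intermediate
9 | (10S)-11-nordrima-5,8-dien-9-yl trifluoromethanesulfonate | C[C@]12CCCC(C)(C)C1=CCC(C)=C2OS(=O)(=O)C(F)(F)F | intermediate
10 | methyl (10S)-drima-5,8-dien-11-oate | C[C@]12CCCC(C)(C)C1=CCC(C)=C2C(=O)OC | intermediate
11 | lithium trienolate of 10 (not isolated) | C[C@]12CCCC(C)(C)C1=CC=C(C)C2=C([O-])OC.[Li+] | intermediate
12 | methyl (9R,10S)-9-hydroxydrima-5,7-dien-11-oate | C[C@]12CCCC(C)(C)C1=CC=C(C)[C@]2(O)C(=O)OC | intermediate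
13 | (9R,10S)-drima-5,7-diene-9,11-diol | C[C@]12CCCC(C)(C)C1=CC=C(C)[C@]2(O)CO | intermediate
14 | (9R,10S)-9,11-O-isopropylidenedrima-5,7-diene-9,11-diol | C[C@]12CCCC(C)(C)C1=CC=C(C)[C@]23COC(C)(C)O3 | intermediate
15 | 6α-boryl (allylic borane) adduct of 14 (not isolated) | C[C@]12CCCC(C)(C)[C@@H]1[C@@H](B)C=C(C)[C@]23COC(C)(C)O3 | intermediate
16 | (5S,6S,9R,10S)-9,11-O-isopropylidenedrim-7-ene-6,9,11-triol | C[C@]12CCCC(C)(C)[C@@H]1[C@@H](O)C=C(C)[C@]23COC(C)(C)O3 | intermediate
17 | (2E,4E,6E)-octa-2,4,6-trienoic acid | C/C=C/C=C/C=C/C(=O)O | starting material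
18 | mixed anhydride of 17 and 2,4,6-trichlorobenzoic acid (not isolated) | C/C=C/C=C/C=C/C(=O)OC(=O)c1c(Cl)cc(Cl)cc1Cl | intermediate
19 | (5S,6S,9R,10S)-9,11-O-isopropylidene-9,11-dihydroxydrim-7-en-6-yl (2E,4E,6E)-octa-2,4,6-trienoate | C[C@]12CCCC(C)(C)[C@@H]1[C@@H](OC(=O)/C=C/C=C/C=C/C)C=C(C)[C@]23COC(C)(C)O3 | intermediate
20 | (5S,6S,9R,10S)-9,11-dihydroxydrim-7-en-6-yl (2E,4E,6E)-octa-2,4,6-trienoate | C[C@]12CCCC(C)(C)[C@@H]1[C@@H](OC(=O)/C=C/C=C/C=C/C)C=C(C)[C@]2(O)CO | intermediate
21 | (5S,6S,9R,10S)-9-hydroxy-11-oxodrim-7-en-6-yl (2E,4E,6E)-octa-2,4,6-trienoate | C/C=C/C=C/C=C/C(=O)O[C@H]1C=C(C)[C@](O)(C=O)[C@@]2(C)CCCC(C)(C)[C@H]12 | target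

**Summary**

Total step count: 14. Longest linear sequence: 14 steps (1 to 21).

Steps most likely to fail:

1. Step 5. The quaternary C10 may migrate in place of C7, or a second insertion or epoxide formation may compete. The fallback fixes the regiochemistry by enolization instead of migratory aptitude. It sets out from 6 and returns at 9. Ketone 6, which can enolize only toward C7, is converted with LiN(i-Pr)2 and Me3SiCl into the trimethylsilyl dienol ether F1. Chloro(methyl)carbenoid (CH3CHCl2, n-BuLi, −40 °C) adds to the enol ether double bond to give the 1-chloro-1-methyl-siloxycyclopropane F2. Heating in toluene opens the cyclopropane with loss of Me3SiCl to the ring-expanded 8-methyl enone (10S)-11-nordrima-5,7-dien-9-one F3. Conjugate reduction with Li[HB(s-Bu)3] and trapping of the enolate with PhNTf2 then gives triflate 9.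

2. Step 8. Deprotonation may occur at the C12 methyl in place of C7, or oxygen may be transferred at C7 or to the β-face. The fallback brings the oxygen in by epoxidation. It sets out from 10 and returns at 13. Ester 10 is reduced with i-Bu2AlH to the allylic alcohol (10S)-drima-5,8-dien-11-ol F4. Hydroxyl-directed epoxidation (VO(acac)2, t-BuOOH) on the face anti to the C10 methyl gives the 8α,9α-epoxy alcohol F5. Epoxide-to-allylic-alcohol isomerization with Al(Oi-Pr)3 in refluxing toluene, with loss of the allylic C7 hydrogen to form the conjugated diene, gives diol 13.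

3. Step 11. Borane may add to the C7=C8 bond or in a 1,4 sense, or the allylic borane may shift, which would erode chemo- and regioselectivity. The fallback hydroborates before the 7,8-alkene exists. It sets out from 10 and returns at 16. Ester 10, whose C5=C6 bond is isolated and whose hindered enoate is inert to borane, is treated with BH3·THF and then NaOH/H2O2 to give methyl (5S,6S,10S)-6-hydroxydrim-8-en-11-oate F6. Silylation (t-BuMe2SiCl, imidazole) gives the silyl ether F7. Deconjugative hydroxylation as in step 8 gives the 9α-hydroxy ester F8. LiAlH4 gives the diol F9, and 2-methoxypropene with PPTS gives the acetonide F10. Bu4NF then removes the silyl group to give 16.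

Further compounds
F1 | step 5 | trimethylsilyl dienol ether of 6 | C[C@]12CCCC(C)(C)C1=CC=C2O[Si](C)(C)C
F2 | step 5 | 1-chloro-1-methyl-siloxycyclopropane adduct of F1 | C[C@]12CCCC(C)(C)C1=CC3C(C)(Cl)C23O[Si](C)(C)C
F3 | step 5 | (10S)-11-nordrima-5,7-dien-9-one | C[C@]12CCCC(C)(C)C1=CC=C(C)C2=O
F4 | step 8 | (10S)-drima-5,8-dien-11-ol | C[C@]12CCCC(C)(C)C1=CCC(C)=C2CO
F5 | step 8 | (10S)-8α,9α-epoxydrim-5-en-11-ol | C[C@]12CCCC(C)(C)C1=CC[C@@]3(C)O[C@@]23CO
F6 | step 11 | methyl (5S,6S,10S)-6-hydroxydrim-8-en-11-oate | C[C@]12CCCC(C)(C)[C@@H]1[C@@H](O)CC(C)=C2C(=O)OC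
F7 | step 11 | methyl 6α-(tert-butyldimethylsilyloxy)drim-8-en-11-oate | C[C@]12CCCC(C)(C)[C@@H]1[C@@H](O[Si](C)(C)C(C)(C)C)CC(C)=C2C(=O)OC
F8 | step 11 | methyl 6α-(tert-butyldimethylsilyloxy)-9α-hydroxydrim-7-en-11-oate | C[C@]12CCCC(C)(C)[C@@H]1[C@@H](O[Si](C)(C)C(C)(C)C)C=C(C)[C@]2(O)C(=O)OC
F9 | step 11 | 6α-(tert-butyldimethylsilyloxy)drim-7-ene-9α,11-diol | C[C@]12CCCC(C)(C)[C@@H]1[C@@H](O[Si](C)(C)C(C)(C)C)C=C(C)[C@]2(O)CO
F10 | step 11 | 6α-(tert-butyldimethylsilyloxy)-9,11-O-isopropylidenedrim-7-ene-9α,11-diol | C[C@]12CCCC(C)(C)[C@@H]1[C@@H](O[Si](C)(C)C(C)(C)C)C=C(C)[C@]23COC(C)(C)O3
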